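**The pitfall.** The easy mistake with this flask was to carry the early share of Z forward to the end, so I built it up one process at a time.

all flasks: Q 0.020 M
- east: D 0.10 M; E 0.020 M; the very flask that is asked about, followed so far
- north-west: D 0.10 M; E 0.030 M; run made earlier
- flask: D 0.100 M; E 0.0200 M; time 15 min

| run | time / min | Z / % | J / % |
|---|---|---|---|
| east | 0.417 | 1.3 | 4.4 |
| east | 0.833 | 3.8 | 7.8 |
| east | 1.33 | 3.0 | 15.0 |
| east | 1.50 | 3.3 | 15.2 |
| east | 2.00 | 5.6 | 21.7 |
| east | 2.50 | 7.8 | 29.0 |
| east | 3.00 | 6.4 | 31.8 |
| north-west | 0.833 | 2.6 | 10.2 |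
| north-west | 1.33 | 1.6 | 15.9 |
| north-west | 2.00 | 3.6 | 24.8 |
| north-west | 3.00 | 5.3 | 34.6 |
| north-west | 5.00 | 6.5 | 49.3 |
| north-west | 6.00 | 7.2 | 53.8 |
| north-west | 10.0 | 17.3 | 61.2 |

(each reading ± 1 percentage point)

- share of Z in Z plus J at 12 s
- share of Z in Z plus J at 15 min



**Main step.** I first let Q pass straight to products. Z plus J in the east run at 3.00 min gave a first-order constant of 0.160 min⁻¹, which put 91.0% of the Q charged into products by 15 min.

**Adding E.** Next I let each J take one E. Supposing E had no other loss, its charge of 0.0200 M exceeded the 0.0182 M that J would take if all that converted Q became J.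

**Adding the loss.** But the north-west run, charged with 0.030 M of E, had reached J of 61.2% at 10.0 min, while Z went from 7.2% to 17.3% over the last interval. I read that as E gone, with 40.8% of it turned into J and the rest lost another way. For the flask this gave 40.8%, the J ceiling, the level in percent of the Q charged at which J stops. The thing to watch was J levelling there while Z kept rising. Z taking the remainder made my share at 15 min 55.2%. At 12 s I made no figure, since the first east reading of Z, 1.3%, stood against a scatter of 1 percentage point.

**The forecast.** It gave 17% at 12 s and 37% at 15 min, holding that “Something stronger is operating”. My share stood higher than its late figure.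

**The flask.** It gave 47.3% at 12 s and 42.0% at 15 min.

    E → L (k = 0.00420 s⁻¹)
    Q → X (k = 0.00290 s⁻¹)
    E + X → J (k = 13.0 M⁻¹ s⁻¹)
    D + X ⇌ Z (K = 36.0 M⁻¹, k = 3.50 M⁻¹ s⁻¹)

**The ceiling again.** At 15.0 min the flask held E at 0%, the limiting reagent, and J at 47.8%, higher than the ceiling of 40.8%. The relaxation of D + X and Z took 1.61 s, shorter than the 15 min of the run, and Z stood at 34.5% beside X at 10.4%. In the neighbour flask with [D] at 0.17 M, the ceiling, made from the charges of Q and E, still read 40.8%; the simulation gave J 44.8% and a share of 47.6%.

The data come from a simulation on assumed constants, and the scatter is random.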